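**Retrosynthetic overview**
1. The target comes from acetylation of the tertiary C12 alcohol of the corresponding 4-hydroxycyclopent-2-enone.
2. The cyclopentenone is the only ring and is formed last but one, from a 2,5-disubstituted furan that already carries both complete side chains. The C8–C12 bond is closed by 4π-conrotatory electrocyclisation of a 2-hydroxypentadienyl cation (oxa-Piancatelli rearrangement). This is the same cation type and the same bond as in the allene oxide → oxidopentadienyl cation → cis-cyclopentenone closure of marine prostanoid biosynthesis, with the C12 oxygen already in place. A chiral counter-anion sets C8 and C12 together.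
3. The furan precursor comes from methyl 4-oxobutanoate, a 5-octenylfurfural and an allenylboronate in a one-pot double allylboration, which sets C4 (S) and the 5E olefin.
4. The 5-octenylfurfural comes from a furfural acetal and (Z)-oct-2-enyl bromide.

Assumption: prostanoid numbering is used (C1 ester carbon, C8 and C12 the ring carbons bearing the chains, C9 the ketone); the sense of induction of the chiral acid in step 6 cannot be predicted with certainty, so the (R)-acid is written and its mirror image is used if the first run favours the other ring diastereomer.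

**Route**

Step 1
Reactants: 1 (2Z)-oct-2-en-1-ol
Product: 2 (2Z)-1-bromooct-2-ene
Conditions: PBr3 (0.4 equiv), pyridine (cat.), Et2O, −20 to 0 °C
Reagents that add atoms: phosphorus tribromide, BrP(Br)Br
Why: Bromination of a primary allylic alcohol with PBr3 (SN2 on the phosphite ester) at low temperature gives the primary bromide without allylic shift or loss of the Z geometry.

Step 2
Reactants: 3 2-(furan-2-yl)-1,3-dioxolane; 2 (2Z)-1-bromooct-2-ene
Product: 6 5-[(2Z)-oct-2-en-1-yl]furan-2-carbaldehyde, via 2-(5-lithiofuran-2-yl)-1,3-dioxolane 4 (not isolated), via octenylfuryl dioxolane 5 (not isolated)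
Conditions: n-BuLi (1.05 equiv), THF, −78 to −20 °C; 2, −78 °C to rt; then 1 M aq. HCl, THF, rt
Reagents that add atoms: water, O
Why: α-Lithiation of the furan acetal at C5, SN2 alkylation of the furyllithium by the primary allylic bromide (as in the alkylation of 2-furyllithiums with prenyl or geranyl bromide) and acid hydrolysis of the dioxolane on work-up give the aldehyde, the isolated Z olefin being inert throughout.

Step 3
Reactants: 7 3-bromoprop-1-yne (propargyl bromide); 8 2,2-dimethylpropane-1,3-diol
Product: 12 5,5-dimethyl-2-(propa-1,2-dien-1-yl)-1,3,2-dioxaborinane, via allenylmagnesium bromide 9 (not isolated), via bromomagnesium allenyl(trimethoxy)borate 10 (not isolated), via allenylboronic acid 11 (not isolated)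
Conditions: Mg, HgCl2 (1 mol%), Et2O, 0 °C; B(OMe)3, −78 °C; 1 M aq. HCl, 0 °C; then 8, MgSO4, Et2O, rt
Reagents that add atoms: trimethyl borate, COB(OC)OC
Why: The propargyl/allenyl Grignard reagent is borylated by trimethyl borate to give the allenylboronic acid, which is esterified with the 1,3-diol (Grignard borylation, boronic ester formation); no stereocentre is formed.

Step 4
Reactants: 12 5,5-dimethyl-2-(propa-1,2-dien-1-yl)-1,3,2-dioxaborinane; 13 (+)-diisopinocampheylborane [from (−)-α-pinene]; 14 methyl 4-oxobutanoate; 6 5-[(2Z)-oct-2-en-1-yl]furan-2-carbaldehyde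
Product: 18 methyl (4S,5E,8R)-4,8-dihydroxy-8-{5-[(2Z)-oct-2-en-1-yl]furan-2-yl}oct-5-enoate, via (E)-γ-borylallyl diisopinocampheylborane 15 (not isolated), via α-boryl homoallyl borinate 16 (not isolated), via bis-O-borylated diol 17 (not isolated)
Conditions: 12 (1.3 equiv), 13 (1.25 equiv), Et2O, −25 to 0 °C; 14 (1.2 equiv), −78 °C, 3 h; 6 (1.0 equiv), −78 °C to rt, 24 h; then NaH2PO4/Na2HPO4 buffer (pH 7), 30% H2O2, 0 °C, 1 h
Reagents that add atoms: none
Why: One-pot double allylboration in which hydroboration of the terminal allene C=C gives the (E)-γ-boryl allylborane 15, Brown-type allylboration of 14 through a chair transition state under control of the isopinocampheyl groups from (−)-α-pinene (Re face of the aldehyde) sets C4 as S, and the resulting α-substituted allylboronate 16 adds to 6 through a chair with the α-substituent equatorial to give the 5E olefin (the 1,5-anti C8 configuration set here is of no consequence because C8 is ionised in step 6).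

Step 5
Reactants: 18 methyl (4S,5E,8R)-4,8-dihydroxy-8-{5-[(2Z)-oct-2-en-1-yl]furan-2-yl}oct-5-enoate
Product: 19 methyl (4S,5E,8R)-4,8-diacetoxy-8-{5-[(2Z)-oct-2-en-1-yl]furan-2-yl}oct-5-enoate
Conditions: Ac2O (4 equiv), pyridine, DMAP (5 mol%), CH2Cl2, 0 °C, on crude 18 at once
Reagents that add atoms: acetic anhydride, CC(=O)OC(C)=O
Why: DMAP-catalysed acylation of both secondary alcohols, done at once on the crude diol so that the 4-hydroxy ester cannot close to the γ-lactone, installs the C4 acetate of the target and turns the furfuryl C8 oxygen into a leaving group without touching a stereocentre.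

Step 6
Reactants: 19 methyl (4S,5E,8R)-4,8-diacetoxy-8-{5-[(2Z)-oct-2-en-1-yl]furan-2-yl}oct-5-enoate
Product: 20 methyl (4S,5E)-4-acetoxy-7-[(1S,5R)-5-hydroxy-5-[(2Z)-oct-2-en-1-yl]-2-oxocyclopent-3-en-1-yl]hept-5-enoate
Conditions: (R)-3,3'-bis(2,4,6-triisopropylphenyl)-1,1'-binaphthyl-2,2'-diyl N-triflylphosphoramide (10 mol%), H2O (5 equiv), CHCl3, 40 °C
Reagents that add atoms: water, O
Why: Proposed new method: the strong chiral Brønsted acid ionises the furfuryl acetate to the 5-alkylfurfuryl cation (the C8 configuration of 19 is lost here), water adds at the furan carbon bearing the octenyl chain, ring opening gives the 2-hydroxypentadienyl cation C8–C9(OH)–C10–C11–C12(OH) held as a hydrogen-bonded contact ion pair by the chiral phosphoramidate, and 4π-conrotatory closure of the C8–C12 bond with the C7 chain and the C12 hydroxyl both outward gives the cyclopentenone with OH trans to the C8 chain (the two chains cis), the counter-anion choosing the sense of conrotation and hence 8S,12R; the closest known reaction types are the acid-catalysed oxa-Piancatelli rearrangement of 5-methyl-2-furylcarbinols and the chiral phosphoric acid catalysed asymmetric aza-Piancatelli rearrangement.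

Step 7
Reactants: 20 methyl (4S,5E)-4-acetoxy-7-[(1S,5R)-5-hydroxy-5-[(2Z)-oct-2-en-1-yl]-2-oxocyclopent-3-en-1-yl]hept-5-enoate
Product: 21 methyl (4S,5E)-4-acetoxy-7-[(1S,5R)-5-acetoxy-5-[(2Z)-oct-2-en-1-yl]-2-oxocyclopent-3-en-1-yl]hept-5-enoate (target)
Conditions: Ac2O (3 equiv), Sc(OTf)3 (5 mol%), MeCN, −20 °C
Reagents that add atoms: acetic anhydride, CC(=O)OC(C)=O
Why: Lewis-acid-catalysed acylation of a hindered tertiary alcohol with Ac2O (Sc(OTf)3-catalysed esterification) runs at low temperature without base, so that retro-aldol opening of the β-hydroxy ketone and epimerisation at C8 are avoided and C4, C8 and C12 stay as set.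

**Compound list**
1 | (2Z)-oct-2-en-1-ol | CCCCC/C=C\CO | starting material
2 | (2Z)-1-bromooct-2-ene | CCCCC/C=C\CBr | intermediate
3 | 2-(furan-2-yl)-1,3-dioxolane | C1COC(O1)c1ccco1 | starting material
4 | 2-(5-lithiofuran-2-yl)-1,3-dioxolane | [Li]c1ccc(o1)C1OCCO1 | intermediate
5 | 2-{5-[(2Z)-oct-2-en-1-yl]furan-2-yl}-1,3-dioxolane | CCCCC/C=C\Cc1ccc(o1)C1OCCO1 | intermediate
6 | 5-[(2Z)-oct-2-en-1-yl]furan-2-carbaldehyde | CCCCC/C=C\Cc1ccc(C=O)o1 | intermediate
7 | 3-bromoprop-1-yne | C#CCBr | starting material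
8 | 2,2-dimethylpropane-1,3-diol | CC(C)(CO)CO | starting material
9 | allenylmagnesium bromide (propa-1,2-dien-1-ylmagnesium bromide) | C=C=C[Mg]Br | intermediate
10 | bromomagnesium trimethoxy(propa-1,2-dien-1-yl)borate | C=C=C[B-](OC)(OC)OC.[Mg+]Br | intermediate
11 | propa-1,2-dien-1-ylboronic acid | C=C=CB(O)O | intermediate
12 | 5,5-dimethyl-2-(propa-1,2-dien-1-yl)-1,3,2-dioxaborinane | C=C=CB1OCC(C)(C)CO1 | intermediate
13 | (+)-diisopinocampheylborane, bis[(1S,2R,3S,5S)-2,6,6-trimethylbicyclo[3.1.1]hept-3-yl]borane | [H]B([C@H]1C[C@H]2C[C@@H]([C@@H]1C)C2(C)C)[C@H]1C[C@H]2C[C@@H]([C@@H]1C)C2(C)C | starting material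
14 | methyl 4-oxobutanoate | COC(=O)CCC=O | starting material
15 | 2-{(1E)-3-[bis(isopinocampheyl)boranyl]prop-1-en-1-yl}-5,5-dimethyl-1,3,2-dioxaborinane | CC1(C)COB(OC1)/C=C/CB([C@H]1C[C@H]2C[C@@H]([C@@H]1C)C2(C)C)[C@H]1C[C@H]2C[C@@H]([C@@H]1C)C2(C)C | intermediate
16 | methyl (4S,5R)-4-{[bis(isopinocampheyl)boranyl]oxy}-5-(5,5-dimethyl-1,3,2-dioxaborinan-2-yl)hept-6-enoate | COC(=O)CC[C@H](OB([C@H]1C[C@H]2C[C@@H]([C@@H]1C)C2(C)C)[C@H]1C[C@H]2C[C@@H]([C@@H]1C)C2(C)C)[C@H](B1OCC(C)(C)CO1)C=C | intermediate
17 | methyl (4S,5E,8R)-4-{[bis(isopinocampheyl)boranyl]oxy}-8-[(5,5-dimethyl-1,3,2-dioxaborinan-2-yl)oxy]-8-{5-[(2Z)-oct-2-en-1-yl]furan-2-yl}oct-5-enoate | COC(=O)CC[C@H](OB([C@H]1C[C@H]2C[C@@H]([C@@H]1C)C2(C)C)[C@H]1C[C@H]2C[C@@H]([C@@H]1C)C2(C)C)/C=C/C[C@@H](OB1OCC(C)(C)CO1)c1ccc(C/C=C\CCCCC)o1 | intermediate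
18 | methyl (4S,5E,8R)-4,8-dihydroxy-8-{5-[(2Z)-oct-2-en-1-yl]furan-2-yl}oct-5-enoate | COC(=O)CC[C@H](O)/C=C/C[C@@H](O)c1ccc(C/C=C\CCCCC)o1 | intermediate
19 | methyl (4S,5E,8R)-4,8-diacetoxy-8-{5-[(2Z)-oct-2-en-1-yl]furan-2-yl}oct-5-enoate | COC(=O)CC[C@H](OC(C)=O)/C=C/C[C@@H](OC(C)=O)c1ccc(C/C=C\CCCCC)o1 | intermediate
20 | methyl (4S,5E)-4-acetoxy-7-[(1S,5R)-5-hydroxy-5-[(2Z)-oct-2-en-1-yl]-2-oxocyclopent-3-en-1-yl]hept-5-enoate | CCCCC/C=C\C[C@@]1(O)C=CC(=O)[C@H]1C/C=C/[C@H](CCC(=O)OC)OC(C)=O | intermediate
21 | methyl (4S,5E)-4-acetoxy-7-[(1S,5R)-5-acetoxy-5-[(2Z)-oct-2-en-1-yl]-2-oxocyclopent-3-en-1-yl]hept-5-enoate | CCCCC/C=C\C[C@@]1(OC(C)=O)C=CC(=O)[C@H]1C/C=C/[C@H](CCC(=O)OC)OC(C)=O | target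

**Step count**
Total: 7 steps. Longest linear sequence: 6 steps (1 → 2 → 6 → 18 → 19 → 20 → 21); step 3 is a one-step side branch.

**Three steps most likely to fail**

Step 6 is the weakest point. The asymmetric rearrangement with water as nucleophile, an alkyl-substituted cation and an acetate leaving group is untested. The likely failures are poor selectivity between the two ring diastereomers and loss of a proton from the cation to give a furyl diene. The fallback sets out from 19 and comes back at 20. Diacetate 19 is rearranged without stereocontrol by Dy(OTf)3 (10 mol%) in MeCN/H2O at 80 °C, conditions of the kind used for such rearrangements. This gives 20 together with an equal amount of its ring diastereomer methyl (4S,5E)-4-acetoxy-7-[(1R,5S)-5-hydroxy-5-[(2Z)-oct-2-en-1-yl]-2-oxocyclopent-3-en-1-yl]hept-5-enoate F1. The two are diastereomers because C4 is fixed, and are separated by preparative HPLC on a chiral stationary phase, after which 20 goes on to step 7.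

Step 4 is next. The E selectivity of the second allylboration depends on the unhindered dioxaborinane, excess reagent can consume 6, and the 4-hydroxy ester can lactonise during work-up. The fallback sets out from 6 and comes back at 19. Aldehyde 6 is propargylated with 7 and Zn in THF/aq. NH4Cl to give racemic 1-{5-[(2Z)-oct-2-en-1-yl]furan-2-yl}but-3-yn-1-ol F2. This is acetylated (Ac2O, pyridine) to 1-{5-[(2Z)-oct-2-en-1-yl]furan-2-yl}but-3-yn-1-yl acetate F3. The terminal alkyne is hydrozirconated with Cp2Zr(H)Cl in CH2Cl2 and transmetalated with Me2Zn in toluene at −65 °C. The (E)-alkenylzinc is added to 14 in the presence of a 3-exo-morpholinoisoborneol ligand of the antipode that directs Re-face delivery, and the zinc alkoxide is quenched with Ac2O. The product is 19 mixed with its C8 epimer methyl (4S,5E,8S)-4,8-diacetoxy-8-{5-[(2Z)-oct-2-en-1-yl]furan-2-yl}oct-5-enoate F4. The mixture is used as such in step 6, where C8 is ionised and both epimers converge on 20.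

Step 2 is third. The furyllithium may attack the allylic bromide in the SN2' sense, and the Z bromide may partly isomerise. The fallback sets out from 3 and comes back at 5, building the Z olefin by a Wittig reaction instead. Acetal 3 is lithiated to 4 as before and opened onto ethylene oxide (THF, −78 to 0 °C) to give 2-[5-(1,3-dioxolan-2-yl)furan-2-yl]ethan-1-ol F5. Oxidation with Dess–Martin periodinane (NaHCO3, CH2Cl2, 0 °C) gives [5-(1,3-dioxolan-2-yl)furan-2-yl]acetaldehyde F6, which is used at once. F6 is treated with the ylide from hexyltriphenylphosphonium bromide and NaN(SiMe3)2 in THF at −78 °C (Z-selective Wittig of a non-stabilised ylide) to give 5, which is hydrolysed to 6 as in step 2.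

**Further compounds**
F1 | step 6 | methyl (4S,5E)-4-acetoxy-7-[(1R,5S)-5-hydroxy-5-[(2Z)-oct-2-en-1-yl]-2-oxocyclopent-3-en-1-yl]hept-5-enoate | CCCCC/C=C\C[C@]1(O)C=CC(=O)[C@@H]1C/C=C/[C@H](CCC(=O)OC)OC(C)=O
F2 | step 4 | racemic 1-{5-[(2Z)-oct-2-en-1-yl]furan-2-yl}but-3-yn-1-ol | CCCCC/C=C\Cc1ccc(o1)C(O)CC#C
F3 | step 4 | racemic 1-{5-[(2Z)-oct-2-en-1-yl]furan-2-yl}but-3-yn-1-yl acetate | CCCCC/C=C\Cc1ccc(o1)C(OC(C)=O)CC#C
F4 | step 4 | methyl (4S,5E,8S)-4,8-diacetoxy-8-{5-[(2Z)-oct-2-en-1-yl]furan-2-yl}oct-5-enoate | COC(=O)CC[C@H](OC(C)=O)/C=C/C[C@H](OC(C)=O)c1ccc(C/C=C\CCCCC)o1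
F5 | step 2 | 2-[5-(1,3-dioxolan-2-yl)furan-2-yl]ethan-1-ol | OCCc1ccc(o1)C1OCCO1
F6 | step 2 | [5-(1,3-dioxolan-2-yl)furan-2-yl]acetaldehyde | O=CCc1ccc(o1)C1OCCO1
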